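4 questions stand on the violet flask, and one quantity carries my reckoning.

| setting | violet | blue | flask |
|---|---|---|---|
| starting material | 0.24 M | 0.12 M | 0.24 M |
| partner | 0.168 M | 0.168 M | 0.168 M |
| temperature | 40 °C | 35 °C | 40 °C |
| remark | the very flask that is asked about, followed so far | run made earlier |  |
| time |  |  | 40 min |

| run | time / min | product / % |
|---|---|---|
| violet | 8.00 | 39.9 |
| violet | 15.0 | 45.1 |
| violet | 25.0 | 48.1 |
| violet | 30.0 | 50.4 |
| blue | 0.417 | 1.5 |
| blue | 1.00 | 3.5 |
| blue | 2.00 | 6.1 |
| blue | 3.00 | 9.7 |

(scatter of a reading: 0.5 percentage points)

- product, in percent of the starting material first charged, at 40 min
- what to do for the largest gain in product; "none" if nothing gains more than 2 percentage points (Monday's / Sunday's / Saturday's / Thursday's / none)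
- product present, with what was taken out counted in, in percent of the starting material first charged, after Monday's
- product present, with what was taken out counted in, in percent of the starting material first charged, after Saturday's

- Monday's: at 40 min add partner, 50.0 % of the amount charged, then wait 12 min
- Sunday's: change nothing and wait 12 min more
- Saturday's: at 40 min take out 90 % of the product then present, then wait 12 min
- Thursday's: at 40 min raise the temperature by 25 K, then wait 12 min

- product that was removed still counts
- steps under discussion: starting material <-> dormant form; starting material + partner + by-product -> product + 2 by-product; starting material + partner -> product + by-product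
- additions bring no volume worth counting

1. Both steps that make product take one partner per product, and the step to the dormant form makes none. Partner is charged in less than starting material, so it is the limiting reagent. c(partner) over c(starting material), as charged, is 70.0 %: this is the partner ceiling, the product that the charged partner can pay for.

2. The first extreme: the dormant form gives starting material back at once, and the violet flask ends at the ceiling. The second extreme: the dormant form gives nothing back, and the product in the violet flask stays near the last reading, 50.4 %.

3. The violet flask lies between them. Its last reading is less than the ceiling, yet the readings rise by 5.3 percentage points from 15.0 min to 30.0 min, more than the scatter.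

4. The room under the ceiling is the partner still free, counted as starting material. I let it shrink exponentially, with a closing time of room over tail rate, 55.5 min. My reckoning for 40 min is 53.6 %, which leaves room of 16 points for Sunday's, Saturday's and Thursday's, since these add no partner.

5. The forecast says 52.8 % (from 51.5 % to 54.2 %), 62 % after Monday's and 55.8 % after Saturday's, and it chooses Monday's: “Monday's is a tentative best.” My figure is higher than its number but inside its range.

6. The simulated flask gives 52.7 %, 58.5 % after Monday's and 55.9 % after Saturday's. The choice is Thursday's, not the forecast's: Thursday's gain of 17 points is more than Monday's 5.8 points. At 40.0 min the violet flask holds 45.6 % as dormant form and 1.72 % as free starting material, with 24.7 % of its partner charge left. The ceiling now leaves room of 17 points, and Thursday's gain fills nearly all of it.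

    starting material ⇌ dormant form (K = 15.0, k = 0.00358 s⁻¹, Ea = 101 kJ mol⁻¹, ΔH = −48.0 kJ mol⁻¹)
    starting material + partner + by-product → product + 2 by-product (k = 0.496 L² mol⁻² s⁻¹, Ea = 57.0 kJ mol⁻¹)
    starting material + partner → product + by-product (k = 0.00372 L mol⁻¹ s⁻¹, Ea = 66.0 kJ mol⁻¹)
    (constants at 40 °C)

7. Second flask: the same charges at 55 °C. The ceiling holds no temperature, so it stays at 70.0 % there. The computed product at 40.0 min is 69.7 %, with 0.44 % of the partner charge left.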